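The flavone is cut at C4–C4a, so that ring C is closed last by an intramolecular Friedel–Crafts acylation of an aryl enol ether. In ring A, O1 sits on C8a, flanked by the methoxylated C8 and the unsubstituted C4a; an acyl carbon tethered through O1 and C2=C3 can therefore reach only C4a. One operation forms the C4–C4a bond and the complete 3-methoxyflavone core with every oxygen in place. The precursor is an (E)-3-aryloxy-3-aryl-2-methoxyacrylic acid, assembled by vinylic substitution of an enol triflate with a ring A phenol whose O7 is masked as a tosylate until the prenyl ether has been installed.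

Key step: step 9

Remark: the acrylate double bond is drawn E throughout (ester or carboxyl cis to the oxygen substituent on the neighbouring carbon), as expected from a chelated enolate and a retentive vinylic substitution; any Z isomer would be carried along, because the push–pull double bond can rotate under the acid of the key step.
Remark: conjugate bases formed in the flask (enolates, phenoxides, carboxylates) are treated as forms of the numbered compound and carry no number of their own.

Step 1
Reactants: 1 2-methoxyresorcinol (2-methoxybenzene-1,3-diol)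
Product: 2 2-methoxy-1,3-phenylene bis(4-methylbenzenesulfonate)
Conditions: TsCl (2.3 equiv), K2CO3, acetone, reflux
Reagents that add atoms: 4-methylbenzenesulfonyl chloride, Cc1ccc(cc1)S(Cl)(=O)=O
Why: Exhaustive O-sulfonylation of both phenols (Schotten–Baumann-type) should give the symmetric bis-tosylate, whose sulfonates shield C4 and C6 in the next step and later supply the O7 protecting group.

Step 2
Reactants: 2 2-methoxy-1,3-phenylene bis(4-methylbenzenesulfonate)
Product: 4 5-hydroxy-2-methoxy-1,3-phenylene bis(4-methylbenzenesulfonate), via pinacol arylboronate 3 (not isolated)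
Conditions: B2pin2 (0.7 equiv), [Ir(OMe)(1,5-cyclooctadiene)]2 (1.5 mol%), 4,4'-di-tert-butyl-2,2'-bipyridine (3 mol%), THF, 80 °C; then KHSO5 (Oxone, 2KHSO5·KHSO4·K2SO4), acetone/H2O, rt
Reagents that add atoms: potassium peroxymonosulfate, [K+].[O-]S(=O)(=O)OO
Why: Sterically governed iridium-catalysed C–H borylation should take place only at C5, the single C–H without an ortho substituent (every C–H of the tosyl rings is ortho to methyl or sulfonyl), and oxidation of the C–B bond by peroxymonosulfate (aryl shift from boron to oxygen) should deliver the phenol in the same flask.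

Step 3
Reactants: 4 5-hydroxy-2-methoxy-1,3-phenylene bis(4-methylbenzenesulfonate)
Product: 5 5-(benzyloxy)-2-methoxy-1,3-phenylene bis(4-methylbenzenesulfonate)
Conditions: BnBr (1.2 equiv), K2CO3, acetone, 50 °C
Reagents that add atoms: benzyl bromide, BrCc1ccccc1
Why: Williamson etherification of the only free phenol should be clean, since aryl tosylates are inert to carbonate in acetone.

Step 4
Reactants: 5 5-(benzyloxy)-2-methoxy-1,3-phenylene bis(4-methylbenzenesulfonate)
Product: 6 5-(benzyloxy)-3-hydroxy-2-methoxyphenyl 4-methylbenzenesulfonate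
Conditions: KOH (2.2 equiv), 1,4-dioxane/H2O, 60 °C; then 1 M HCl
Reagents that add atoms: none
Why: Alkaline hydrolysis of an aryl sulfonate proceeds by attack of hydroxide at sulfur; after the first cleavage the ring carries a phenoxide, so the second sulfonate would have to leave as a dianion and should react much more slowly, which allows a stop at the monophenol (the two tosylates are equivalent by symmetry, so either cleavage gives 6).

Step 5
Reactants: 7 methyl methoxyacetate; 8 4-(benzyloxy)benzoyl chloride
Product: 9 methyl 3-[4-(benzyloxy)phenyl]-2-methoxy-3-oxopropanoate (racemic)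
Conditions: 7 (2.1 equiv), LiN(SiMe3)2 (2.1 equiv), THF, −78 °C; then 8 (1.0 equiv), −78 → 0 °C; aq. NH4Cl
Reagents that add atoms: none
Why: Crossed Claisen condensation, in which the lithium ester enolate is C-acylated by the acid chloride and the second equivalent of enolate deprotonates the more acidic keto ester, which prevents double acylation; the enolisable stereocenter at C2 is formed racemic and disappears in step 6.

Step 6
Reactants: 9 methyl 3-[4-(benzyloxy)phenyl]-2-methoxy-3-oxopropanoate
Product: 10 methyl (2E)-3-[4-(benzyloxy)phenyl]-2-methoxy-3-{[(trifluoromethyl)sulfonyl]oxy}prop-2-enoate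
Conditions: NaH, THF, 0 °C; then Tf2O, −78 → 0 °C
Reagents that add atoms: trifluoromethanesulfonic anhydride, O=S(=O)(OS(=O)(=O)C(F)(F)F)C(F)(F)F
Why: O-Sulfonylation of the sodium enolate of a β-keto ester, whose chelated U-shaped form holds the enolate oxygen cis to the ester, should give the E enol triflate.

Step 7
Reactants: 6 5-(benzyloxy)-3-hydroxy-2-methoxyphenyl 4-methylbenzenesulfonate; 10 methyl (2E)-3-[4-(benzyloxy)phenyl]-2-methoxy-3-{[(trifluoromethyl)sulfonyl]oxy}prop-2-enoate
Product: 11 methyl (2E)-3-[5-(benzyloxy)-2-methoxy-3-{[(4-methylphenyl)sulfonyl]oxy}phenoxy]-3-[4-(benzyloxy)phenyl]-2-methoxyprop-2-enoate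
Conditions: Cs2CO3 (1.5 equiv), MeCN, rt → 50 °C
Reagents that add atoms: none
Why: Nucleophilic vinylic substitution by addition–elimination, in which the caesium phenoxide adds to C3 of the β-triflyloxy acrylate and the resulting ester enolate expels triflate, follows the classical preparation of 3-aryloxyacrylates from phenoxides and β-halo or β-sulfonyloxy acrylates and should retain the geometry.

Step 8
Reactants: 11 methyl (2E)-3-[5-(benzyloxy)-2-methoxy-3-{[(4-methylphenyl)sulfonyl]oxy}phenoxy]-3-[4-(benzyloxy)phenyl]-2-methoxyprop-2-enoate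
Product: 12 (2E)-3-[5-(benzyloxy)-2-methoxy-3-{[(4-methylphenyl)sulfonyl]oxy}phenoxy]-3-[4-(benzyloxy)phenyl]-2-methoxyprop-2-enoic acid
Conditions: LiOH (3 equiv), THF/H2O, rt; then 1 M HCl, 0 °C
Reagents that add atoms: lithium hydroxide, [Li+].[OH-]
Why: Saponification by acyl–oxygen cleavage is routine for 3-aryloxyacrylates, and at room temperature hydroxide should attack the ester carbonyl, activated by the α-methoxy group, much faster than the sulfur of the aryl tosylate.

Step 9
Reactants: 12 (2E)-3-[5-(benzyloxy)-2-methoxy-3-{[(4-methylphenyl)sulfonyl]oxy}phenoxy]-3-[4-(benzyloxy)phenyl]-2-methoxyprop-2-enoic acid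
Product: 14 5-(benzyloxy)-2-[4-(benzyloxy)phenyl]-3,8-dimethoxy-4-oxo-4H-chromen-7-yl 4-methylbenzenesulfonate, via mixed trifluoroacetic anhydride 13 (not isolated)
Conditions: (CF3CO)2O (5 equiv), CH2Cl2, 0 °C → rt
Reagents that add atoms: none
Why: Trifluoroacetic anhydride should turn the acid into mixed anhydride 13, whose acyl carbon, made acylium-like by the trifluoroacetic acid set free, is attacked by C4a of ring A; loss of the C4a proton restores the arene and completes the 4-pyranone. The closest known reaction type is the intramolecular Friedel–Crafts acylation of 3-aryloxyacrylic acids to chromones and flavones (Ruhemann-type cyclization). Ring C (C4, C3, C2, O1, C8a, C4a) closes in a 6-exo-trig electrophilic aromatic substitution, the carbonyl oxygen staying outside the ring. No stereocenter is formed. The step needs site selectivity, and the substrate secures it: the tether through O1 spans only to the carbons ortho to O1, of which C8 bears the methoxy group, C6 lies out of reach, and C4a is further activated by the ortho 5-benzyloxy group, which outweighs the attenuation by the para 7-tosylate. Closure onto ring B would require the carboxyl cis to the aryl group, a strained five-membered indenone and attack at a carbon meta to O4', so the E geometry (carboxyl cis to the aryloxy group), which acid-mediated rotation about the push–pull C2–C3 bond can also supply, directs the acyl group to C4a.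

Step 10
Reactants: 14 5-(benzyloxy)-2-[4-(benzyloxy)phenyl]-3,8-dimethoxy-4-oxo-4H-chromen-7-yl 4-methylbenzenesulfonate
Product: 15 5-hydroxy-2-(4-hydroxyphenyl)-3,8-dimethoxy-4-oxo-4H-chromen-7-yl 4-methylbenzenesulfonate
Conditions: H2 (1 atm), Pd/C (10% palladium on carbon), EtOAc/THF, rt
Reagents that add atoms: none
Why: Hydrogenolysis should remove both benzyl ethers, which were chosen because they tolerate the acid of step 9, while the aryl tosylate and the tetrasubstituted, vinylogous-ester C2=C3 bond are not reduced under neutral conditions.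

Step 11
Reactants: 15 5-hydroxy-2-(4-hydroxyphenyl)-3,8-dimethoxy-4-oxo-4H-chromen-7-yl 4-methylbenzenesulfonate; 16 prenyl bromide (1-bromo-3-methylbut-2-ene)
Product: 17 5-hydroxy-3,8-dimethoxy-2-{4-[(3-methylbut-2-en-1-yl)oxy]phenyl}-4-oxo-4H-chromen-7-yl 4-methylbenzenesulfonate
Conditions: 16 (1.1 equiv), K2CO3 (1.2 equiv), acetone, rt
Reagents that add atoms: none
Why: Williamson O-alkylation (SN2) should occur at the 4'-phenoxide only, because the 5-hydroxyl is held in a hydrogen bond to the C4 carbonyl and is far less acidic and nucleophilic, and O7 is blocked as the tosylate.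

Step 12
Reactants: 17 5-hydroxy-3,8-dimethoxy-2-{4-[(3-methylbut-2-en-1-yl)oxy]phenyl}-4-oxo-4H-chromen-7-yl 4-methylbenzenesulfonate
Product: 18 5,7-dihydroxy-3,8-dimethoxy-2-{4-[(3-methylbut-2-en-1-yl)oxy]phenyl}-4H-chromen-4-one (5,7-dihydroxy-3,8-dimethoxy-4'-prenyloxyflavone)
Conditions: KOH (3 equiv), MeOH/H2O, 50 °C; then AcOH
Reagents that add atoms: none
Why: Alkaline cleavage of the aryl sulfonate at sulfur should be fast because O7 leaves as a vinylogous carboxylate conjugated to the C4 carbonyl, and the prenyl ether, the methyl ethers and the chromone are stable to base.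

Compound list
1 | 2-methoxyresorcinol (2-methoxybenzene-1,3-diol) | COc1c(O)cccc1O | starting material
2 | 2-methoxy-1,3-phenylene bis(4-methylbenzenesulfonate) | COc1c(OS(=O)(=O)c2ccc(C)cc2)cccc1OS(=O)(=O)c1ccc(C)cc1 | intermediate
3 | 2-methoxy-5-(4,4,5,5-tetramethyl-1,3,2-dioxaborolan-2-yl)-1,3-phenylene bis(4-methylbenzenesulfonate) | COc1c(OS(=O)(=O)c2ccc(C)cc2)cc(B2OC(C)(C)C(C)(C)O2)cc1OS(=O)(=O)c1ccc(C)cc1 | intermediate (not isolated)
4 | 5-hydroxy-2-methoxy-1,3-phenylene bis(4-methylbenzenesulfonate) | COc1c(OS(=O)(=O)c2ccc(C)cc2)cc(O)cc1OS(=O)(=O)c1ccc(C)cc1 | intermediate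
5 | 5-(benzyloxy)-2-methoxy-1,3-phenylene bis(4-methylbenzenesulfonate) | COc1c(OS(=O)(=O)c2ccc(C)cc2)cc(OCc2ccccc2)cc1OS(=O)(=O)c1ccc(C)cc1 | intermediate
6 | 5-(benzyloxy)-3-hydroxy-2-methoxyphenyl 4-methylbenzenesulfonate | COc1c(O)cc(OCc2ccccc2)cc1OS(=O)(=O)c1ccc(C)cc1 | intermediate
7 | methyl methoxyacetate | COCC(=O)OC | starting material
8 | 4-(benzyloxy)benzoyl chloride | O=C(Cl)c1ccc(OCc2ccccc2)cc1 | starting material
9 | methyl 3-[4-(benzyloxy)phenyl]-2-methoxy-3-oxopropanoate (racemic) | COC(C(=O)OC)C(=O)c1ccc(OCc2ccccc2)cc1 | intermediate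
10 | methyl (2E)-3-[4-(benzyloxy)phenyl]-2-methoxy-3-{[(trifluoromethyl)sulfonyl]oxy}prop-2-enoate | COC(=O)/C(OC)=C(\OS(=O)(=O)C(F)(F)F)c1ccc(OCc2ccccc2)cc1 | intermediate
11 | methyl (2E)-3-[5-(benzyloxy)-2-methoxy-3-{[(4-methylphenyl)sulfonyl]oxy}phenoxy]-3-[4-(benzyloxy)phenyl]-2-methoxyprop-2-enoate | COC(=O)/C(OC)=C(\Oc1cc(OCc2ccccc2)cc(OS(=O)(=O)c2ccc(C)cc2)c1OC)c1ccc(OCc2ccccc2)cc1 | intermediate
12 | (2E)-3-[5-(benzyloxy)-2-methoxy-3-{[(4-methylphenyl)sulfonyl]oxy}phenoxy]-3-[4-(benzyloxy)phenyl]-2-methoxyprop-2-enoic acid | OC(=O)/C(OC)=C(\Oc1cc(OCc2ccccc2)cc(OS(=O)(=O)c2ccc(C)cc2)c1OC)c1ccc(OCc2ccccc2)cc1 | intermediate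
13 | (2E)-3-[5-(benzyloxy)-2-methoxy-3-{[(4-methylphenyl)sulfonyl]oxy}phenoxy]-3-[4-(benzyloxy)phenyl]-2-methoxyprop-2-enoic trifluoroacetic anhydride | O=C(OC(=O)C(F)(F)F)/C(OC)=C(\Oc1cc(OCc2ccccc2)cc(OS(=O)(=O)c2ccc(C)cc2)c1OC)c1ccc(OCc2ccccc2)cc1 | intermediate (not isolated)
14 | 5-(benzyloxy)-2-[4-(benzyloxy)phenyl]-3,8-dimethoxy-4-oxo-4H-chromen-7-yl 4-methylbenzenesulfonate | COc1c(-c2ccc(OCc3ccccc3)cc2)oc2c(OC)c(OS(=O)(=O)c3ccc(C)cc3)cc(OCc3ccccc3)c2c1=O | intermediate
15 | 5-hydroxy-2-(4-hydroxyphenyl)-3,8-dimethoxy-4-oxo-4H-chromen-7-yl 4-methylbenzenesulfonate | COc1c(-c2ccc(O)cc2)oc2c(OC)c(OS(=O)(=O)c3ccc(C)cc3)cc(O)c2c1=O | intermediate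
16 | prenyl bromide (1-bromo-3-methylbut-2-ene) | CC(C)=CCBr | starting material
17 | 5-hydroxy-3,8-dimethoxy-2-{4-[(3-methylbut-2-en-1-yl)oxy]phenyl}-4-oxo-4H-chromen-7-yl 4-methylbenzenesulfonate | COc1c(-c2ccc(OCC=C(C)C)cc2)oc2c(OC)c(OS(=O)(=O)c3ccc(C)cc3)cc(O)c2c1=O | intermediate
18 | 5,7-dihydroxy-3,8-dimethoxy-2-{4-[(3-methylbut-2-en-1-yl)oxy]phenyl}-4H-chromen-4-one | COc1c(-c2ccc(OCC=C(C)C)cc2)oc2c(OC)c(O)cc(O)c2c1=O | target

Total step count: 12. Longest linear sequence: 10 steps (steps 1–4 and 7–12); steps 5 and 6 form the second branch.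

Steps most likely to fail

Step 9. The ring closure may be too slow, because the tosylate para to C4a lowers the nucleophilicity of ring A and the push–pull acylium is a weak electrophile. Acid-promoted loss of benzyl groups or hydrolytic cleavage of the enol ether on work-up could then take over. The fallback forms O1–C2 last and sets out from 6. Esterification with methoxyacetyl chloride (pyridine, CH2Cl2) would give 5-(benzyloxy)-2-methoxy-3-{[(4-methylphenyl)sulfonyl]oxy}phenyl methoxyacetate F1. A chelation-controlled Fries rearrangement (BF3·OEt2, 1,2-dichloroethane, 60 °C) should move the acyl group to the carbon ortho to the phenol and give 5-(benzyloxy)-3-hydroxy-2-methoxy-4-(methoxyacetyl)phenyl 4-methylbenzenesulfonate F2. A one-pot Baker–Venkataraman C-aroylation with 8 (LiN(SiMe3)2, 3 equiv, THF, −78 °C → rt) would give the 1,3-diketone 5-(benzyloxy)-4-{3-[4-(benzyloxy)phenyl]-2-methoxy-3-oxopropanoyl}-3-hydroxy-2-methoxyphenyl 4-methylbenzenesulfonate F3 (racemic). Cyclodehydration (AcOH, catalytic H2SO4, 60 °C) brings the route back at 14.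

Step 7. The phenoxide may attack the sulfur of the triflate instead of C3 (sulfonyl transfer that regenerates the keto ester), or the addition at the tetrasubstituted, donor-substituted C3 may be too slow. The fallback sets out from 6 and 10 and forms the same O–C3 bond by C–O cross-coupling under catalysis by zerovalent palladium (Pd2(dibenzylideneacetone)3, 2-(di-tert-butylphosphino)biphenyl, K3PO4, toluene, 80 °C). This is a known route from vinyl triflates and phenols to aryl enol ethers; it runs through oxidative addition and reductive elimination and so does not depend on the electrophilicity of C3. It comes back at 11 and makes no new compound (F0).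

Step 4. Hydrolysis may run on to the second sulfonate or stop short, leaving a mixture of bis-tosylate, monophenol and diol. The fallback sets out from 5. Exhaustive cleavage (KOH, 5 equiv, 1,4-dioxane/H2O, 90 °C) would give 5-(benzyloxy)-2-methoxybenzene-1,3-diol F4. Monotosylation with one equivalent of TsCl (K2CO3, acetone, 0 °C → rt), with recovered diol and bis-tosylate recycled, comes back at 6.

Further compounds
F1 | step 9 | 5-(benzyloxy)-2-methoxy-3-{[(4-methylphenyl)sulfonyl]oxy}phenyl methoxyacetate | COCC(=O)Oc1cc(OCc2ccccc2)cc(OS(=O)(=O)c2ccc(C)cc2)c1OC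
F2 | step 9 | 5-(benzyloxy)-3-hydroxy-2-methoxy-4-(methoxyacetyl)phenyl 4-methylbenzenesulfonate | COCC(=O)c1c(O)c(OC)c(OS(=O)(=O)c2ccc(C)cc2)cc1OCc1ccccc1
F3 | step 9 | 5-(benzyloxy)-4-{3-[4-(benzyloxy)phenyl]-2-methoxy-3-oxopropanoyl}-3-hydroxy-2-methoxyphenyl 4-methylbenzenesulfonate (racemic) | COC(C(=O)c1ccc(OCc2ccccc2)cc1)C(=O)c1c(O)c(OC)c(OS(=O)(=O)c2ccc(C)cc2)cc1OCc1ccccc1
F0 | step 7 | none | none
F4 | step 4 | 5-(benzyloxy)-2-methoxybenzene-1,3-diol | COc1c(O)cc(OCc2ccccc2)cc1O
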